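**Strategy.** The cyclohexene ring is disconnected at C2–C3 and C1–C6 (C1 quaternary carbinol, C7 its CH2, C2 CHOAc, C3 CHOBz, C4=C5, C6 CHOH) into an E,E-1,4-dioxygenated butadiene and a cyclic enediol carbonate bearing the C7 carbonyl. One copper–bis(oxazoline)-catalysed Diels–Alder reaction closes the ring and sets C1, C2, C3 and C6 at once. It exploits the pattern of cis O3/O6 flanking C4=C5, with cis O1/O2 on the opposite face and C7 on the O3/O6 face, which is the imide-endo adduct. The diene carries the final O3 benzoate and a silyl ether at O6; the dienophile is a 2-oxo-1,3-dioxole-4-carbonyl oxazolidinone whose carbonate carbon later becomes the O2 acetate carbonyl.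

Key step: step 6

Remarks before the steps:
- Numbering: the atom labels C1–C7 and O1, O2, O3, O6, O7 of the target are used for all ring compounds.
- Structure check: 13 has the same spatial arrangement at C1, C2, C3 and C6 as 17 (O1/O2 on one face; O3, O6 and C7 on the other), so no structure needed correction; the change of descriptor at C1 along the route comes from CIP priorities only.
- Assumption: the copper-bound dienophile is taken to react, like acryloyl oxazolidinones, through the planar chelate with C1=C2 syn to the imide C=O; on this model the (R,R) ligand exposes the required face, and the (S,S) ligand is the remedy if the sense proves opposite.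
- Materials: 1, 10 and (R,R)-tBu-box, (4R,4'R)-2,2'-(propane-2,2-diyl)bis(4-tert-butyl-4,5-dihydro-1,3-oxazole), are taken as purchasable.

Step 1
Reactants: 1 (1E,3E)-buta-1,3-diene-1,4-diyl diacetate
Product: 3 (1E,3E)-4-[(tert-butyldimethylsilyl)oxy]buta-1,3-dien-1-yl acetate, via lithium acetoxydienolate 2 (not isolated)
Conditions: MeLi (2.0 equiv), THF, −78 → −40 °C; then TBSCl (1.2 equiv), DMPU, −78 → 0 °C
Reagents that add atoms: tert-butyldimethylsilyl chloride, CC(C)(C)[Si](C)(C)Cl
Why: Cleavage of one enol acetate by MeLi (the second equivalent consumes the acetone released) should give the lithium dienolate with the E,E geometry intact, the anionic mono-enolate resisting a second cleavage, and O-silylation of this aldehyde dienolate in THF/DMPU should give the silyl dienol ether with no stereocentre formed.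

Step 2
Reactants: 3 (1E,3E)-4-[(tert-butyldimethylsilyl)oxy]buta-1,3-dien-1-yl acetate
Product: 5 (1E,3E)-4-[(tert-butyldimethylsilyl)oxy]buta-1,3-dien-1-yl benzoate, via lithium silyloxydienolate 4 (not isolated)
Conditions: MeLi (2.0 equiv), THF, −78 °C; then BzCl (2.2 equiv), DMPU, −78 → 0 °C
Reagents that add atoms: benzoyl chloride, O=C(Cl)c1ccccc1
Why: The same enol-ester cleavage, which a tert-butyldimethylsilyl enol ether should tolerate at −78 °C, gives the silyloxy dienolate, and O-acylation of an aldehyde dienolate by an acid chloride in a polar medium should install the enol benzoate with retention of the E,E geometry and no stereocentre.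

Step 3
Reactants: 6 glycerol carbonate (racemic 4-(hydroxymethyl)-1,3-dioxolan-2-one)
Product: 7 racemic 2-oxo-1,3-dioxolane-4-carboxylic acid
Conditions: PhI(OAc)2 (2.2 equiv), TEMPO (0.2 equiv), MeCN/H2O 1:1, rt
Reagents that add atoms: water, O
Why: Nitroxyl-mediated oxidation of a primary alcohol in aqueous MeCN runs through the aldehyde hydrate to the carboxylic acid under mildly acidic conditions that a five-membered cyclic carbonate should survive, and the stereocentre is of no consequence because step 5 removes it.

Step 4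
Reactants: 7 racemic 2-oxo-1,3-dioxolane-4-carboxylic acid
Product: 9 racemic 4-bromo-2-oxo-1,3-dioxolane-4-carbonyl chloride, via acid chloride 8 (not isolated)
Conditions: SOCl2 (neat), 65 °C; then NBS (1.2 equiv), 48% HBr (cat.), 85 °C
Reagents that add atoms: thionyl chloride, O=S(Cl)Cl; N-bromosuccinimide, O=C1CCC(=O)N1Br
Why: Hell–Volhard–Zelinsky α-bromination in its NBS/HBr/SOCl2 form should brominate the acid chloride at its only enolisable position (C4 of the dioxolane) while the acid-stable carbonate is a spectator, and the racemic stereocentre so formed is removed in step 5.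

Step 5
Reactants: 9 racemic 4-bromo-2-oxo-1,3-dioxolane-4-carbonyl chloride; 10 3-(trimethylsilyl)oxazolidin-2-one
Product: 12 3-(2-oxo-1,3-dioxole-4-carbonyl)oxazolidin-2-one, via bromo imide 11 (not isolated)
Conditions: toluene, 80 °C (−Me3SiCl); then Et3N (1.05 equiv), CH2Cl2, 0 °C → rt
Reagents that add atoms: none
Why: Base-free N-acylation of the N-silyl carbamate by the acid chloride, driven by loss of Me3SiCl, is followed by E2 dehydrobromination in which Et3N can only take a ring CH2 hydrogen and so should give the conjugated endocyclic enol carbonate, as in the dehydrochlorination of chloroethylene carbonate to vinylene carbonate, with no stereocentre left.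

Step 6
Reactants: 5 (1E,3E)-4-[(tert-butyldimethylsilyl)oxy]buta-1,3-dien-1-yl benzoate; 12 3-(2-oxo-1,3-dioxole-4-carbonyl)oxazolidin-2-one
Product: 13 (3aS,4S,7R,7aS)-4-[(tert-butyldimethylsilyl)oxy]-2-oxo-3a-(2-oxo-1,3-oxazolidine-3-carbonyl)-3a,4,7,7a-tetrahydro-1,3-benzodioxol-7-yl benzoate (carbonate oxygens O1/O2 cis on one face; O3 benzoate, O6 silyl ether and the C7 imide on the other)
Conditions: [Cu((R,R)-tBu-box)](SbF6)2 (10 mol %, from CuCl2, (R,R)-tBu-box and AgSbF6), 5 (1.5 equiv), 4 Å MS, CH2Cl2, −40 → −20 °C
Reagents that add atoms: none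
Why: Proposed new method: the two imide carbonyls of 12 chelate the square-planar divalent copper centre, which lowers the LUMO of C1=C2, and the diene should add in a concerted but asynchronous [4+2] cycloaddition in which the C2–C3 bond to the β-carbon is the more advanced. The closest known reaction type is the [Cu(tBu-box)](SbF6)2-catalysed Diels–Alder reaction of acryloyl oxazolidinones with 1-acyloxy and other 1-heteroatom dienes, together with thermal cycloadditions of vinylene carbonate; a dioxolone-carbonyl imide has not served as the dienophile. Ring A (the cyclohexene) closes by intermolecular suprafacial–suprafacial [4+2] cycloaddition that forms C2–C3 and C1–C6. C1 and C2 keep the cis O1/O2 relation fixed by the dioxolone ring, C3 and C6 receive the cis O3/O6 relation from the E,E geometry of the diene, the endo position of the chelated imide places C7 on the O3/O6 face, and the (R,R) ligand blocks the Re face of C1 so that the diene adds to the C1-Si/C2-Si face and sets the absolute configuration. The step needs regio-, endo- and facial selectivity: the stronger silyloxy donor makes the benzoyloxy-bearing terminus C3 the nucleophilic end that bonds to the β-carbon C2, the bidentate imide secures the endo mode, and the single chelate geometry secures the face.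

Step 7
Reactants: 13 the cycloadduct
Product: 14 (3aS,4S,7R,7aS)-4-[(tert-butyldimethylsilyl)oxy]-3a-(hydroxymethyl)-2-oxo-3a,4,7,7a-tetrahydro-1,3-benzodioxol-7-yl benzoate
Conditions: NaBH4 (2 equiv), THF/H2O 4:1, 0 °C; pH 7 buffer quench
Reagents that add atoms: none
Why: Borohydride reduction of an N-acyl oxazolidinone in wet THF attacks the activated exocyclic imide carbonyl and runs through the aldehyde to the primary alcohol, while benzoate, cyclic carbonate and silyl ether should be inert at 0 °C (a short reaction time and a neutral quench keep the carbonate from migrating to O7) and no stereocentre is touched.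

Step 8
Reactants: 14 the primary alcohol
Product: 15 (3aS,4S,7R,7aS)-3a-[(benzoyloxy)methyl]-4-[(tert-butyldimethylsilyl)oxy]-2-oxo-3a,4,7,7a-tetrahydro-1,3-benzodioxol-7-yl benzoate
Conditions: BzCl (1.3 equiv), pyridine, DMAP (cat.), CH2Cl2, 0 °C
Reagents that add atoms: benzoyl chloride, O=C(Cl)c1ccccc1
Why: DMAP-catalysed esterification should acylate the only free hydroxyl, the primary C7 alcohol, without touching a stereocentre.

Step 9
Reactants: 15 the bis(benzoate) carbonate
Product: 16 [(1S,2S,3R,6S)-2-(acetyloxy)-3-(benzoyloxy)-6-[(tert-butyldimethylsilyl)oxy]-1-hydroxycyclohex-4-en-1-yl]methyl benzoate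
Conditions: MeLi (1.2 equiv), THF, −78 °C; sat. aq. NH4Cl quench at −78 °C
Reagents that add atoms: methyllithium, [Li]C
Why: Organolithium opening of a cyclic carbonate to a hydroxy ester should be selective at −78 °C because the strained five-membered carbonate is more electrophilic than the two benzoates, and the tetrahedral adduct should collapse by expelling the hindered tertiary O1 alkoxide so that the former carbonate carbon becomes the O2 acetyl carbonyl, O2 is never free beside the O3 benzoate, and no stereocentre is touched.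

Step 10
Reactants: 16 the silyl ether
Product: 17 [(1R,2S,3R,6S)-2-(acetyloxy)-3-(benzoyloxy)-1,6-dihydroxycyclohex-4-en-1-yl]methyl benzoate (HY-N2634)
Conditions: HF·pyridine, pyridine/THF, 0 °C → rt
Reagents that add atoms: none
Why: Fluoride-mediated desilylation under mildly acidic conditions should free the allylic O6 hydroxyl without the acyl migration that basic fluoride could cause and without touching a stereocentre.

**Compound list**
1 | (1E,3E)-buta-1,3-diene-1,4-diyl diacetate | CC(=O)O/C=C/C=C/OC(C)=O | starting material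
2 | lithium (1E,3E)-4-(acetyloxy)buta-1,3-dien-1-olate | [Li+].[O-]/C=C/C=C/OC(C)=O | intermediate
3 | (1E,3E)-4-[(tert-butyldimethylsilyl)oxy]buta-1,3-dien-1-yl acetate | CC(=O)O/C=C/C=C/O[Si](C)(C)C(C)(C)C | intermediate
4 | lithium (1E,3E)-4-[(tert-butyldimethylsilyl)oxy]buta-1,3-dien-1-olate | [Li+].[O-]/C=C/C=C/O[Si](C)(C)C(C)(C)C | intermediate
5 | (1E,3E)-4-[(tert-butyldimethylsilyl)oxy]buta-1,3-dien-1-yl benzoate | O=C(O/C=C/C=C/O[Si](C)(C)C(C)(C)C)c1ccccc1 | intermediate
6 | glycerol carbonate, racemic 4-(hydroxymethyl)-1,3-dioxolan-2-one | O=C1OCC(CO)O1 | starting material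
7 | racemic 2-oxo-1,3-dioxolane-4-carboxylic acid | O=C1OCC(C(=O)O)O1 | intermediate
8 | racemic 2-oxo-1,3-dioxolane-4-carbonyl chloride | O=C1OCC(C(=O)Cl)O1 | intermediate
9 | racemic 4-bromo-2-oxo-1,3-dioxolane-4-carbonyl chloride | O=C1OCC(Br)(C(=O)Cl)O1 | intermediate
10 | 3-(trimethylsilyl)oxazolidin-2-one | C[Si](C)(C)N1CCOC1=O | starting material
11 | racemic 3-(4-bromo-2-oxo-1,3-dioxolane-4-carbonyl)oxazolidin-2-one | O=C1OCC(Br)(C(=O)N2CCOC2=O)O1 | intermediate
12 | 3-(2-oxo-1,3-dioxole-4-carbonyl)oxazolidin-2-one | O=C1OC=C(O1)C(=O)N1CCOC1=O | intermediate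
13 | (3aS,4S,7R,7aS)-4-[(tert-butyldimethylsilyl)oxy]-2-oxo-3a-(2-oxo-1,3-oxazolidine-3-carbonyl)-3a,4,7,7a-tetrahydro-1,3-benzodioxol-7-yl benzoate | O=C1O[C@H]2[C@H](OC(=O)c3ccccc3)C=C[C@H](O[Si](C)(C)C(C)(C)C)[C@]2(O1)C(=O)N1CCOC1=O | intermediate
14 | (3aS,4S,7R,7aS)-4-[(tert-butyldimethylsilyl)oxy]-3a-(hydroxymethyl)-2-oxo-3a,4,7,7a-tetrahydro-1,3-benzodioxol-7-yl benzoate | O=C1O[C@H]2[C@H](OC(=O)c3ccccc3)C=C[C@H](O[Si](C)(C)C(C)(C)C)[C@]2(O1)CO | intermediate
15 | (3aS,4S,7R,7aS)-3a-[(benzoyloxy)methyl]-4-[(tert-butyldimethylsilyl)oxy]-2-oxo-3a,4,7,7a-tetrahydro-1,3-benzodioxol-7-yl benzoate | O=C1O[C@H]2[C@H](OC(=O)c3ccccc3)C=C[C@H](O[Si](C)(C)C(C)(C)C)[C@]2(O1)COC(=O)c1ccccc1 | intermediate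
16 | [(1S,2S,3R,6S)-2-(acetyloxy)-3-(benzoyloxy)-6-[(tert-butyldimethylsilyl)oxy]-1-hydroxycyclohex-4-en-1-yl]methyl benzoate | CC(=O)O[C@H]1[C@H](OC(=O)c2ccccc2)C=C[C@H](O[Si](C)(C)C(C)(C)C)[C@]1(O)COC(=O)c1ccccc1 | intermediate
17 | [(1R,2S,3R,6S)-2-(acetyloxy)-3-(benzoyloxy)-1,6-dihydroxycyclohex-4-en-1-yl]methyl benzoate | CC(=O)O[C@H]1[C@H](OC(=O)c2ccccc2)C=C[C@H](O)[C@]1(O)COC(=O)c1ccccc1 | target

**Step count.** Total: 10 steps. Longest linear sequence: 8 steps (steps 3 to 10; the diene arm, steps 1 and 2, joins at step 6).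

**Steps most likely to fail, each with a fallback**

1. Step 6, the cycloaddition. The risks are poor endo or facial selectivity, a stepwise Michael-type pathway that erodes the cis O3/O6 relation, or loss of the silyl enol ether to the cationic Lewis acid. The fallback replaces catalyst control by a covalently bound oxazolidinone auxiliary under aluminium chelation, which is known chemistry for acyl oxazolidinones. It sets out from 9, which is condensed with (S)-4-benzyloxazolidin-2-one (Et3N, DMAP cat., CH2Cl2, 0 °C) to give the bromo imide (4S)-4-benzyl-3-(4-bromo-2-oxo-1,3-dioxolane-4-carbonyl)oxazolidin-2-one F1. The same base removes HBr from it to give the auxiliary dienophile (4S)-4-benzyl-3-(2-oxo-1,3-dioxole-4-carbonyl)oxazolidin-2-one F2. Cycloaddition of F2 with 5 under Me2AlCl (1.4 equiv, CH2Cl2, −78 °C), in which the benzyl group of the chelated imide shields the Re face of C1, should give the auxiliary-bearing cycloadduct (3aS,4S,7R,7aS)-3a-[(4S)-4-benzyl-2-oxo-1,3-oxazolidine-3-carbonyl]-4-[(tert-butyldimethylsilyl)oxy]-2-oxo-3a,4,7,7a-tetrahydro-1,3-benzodioxol-7-yl benzoate F3. Reduction with NaBH4 (THF/H2O, 0 °C) cleaves the auxiliary and comes back to the route at 14.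

2. Step 9, the carbonate opening. The risks are competing attack of MeLi on the benzoates, or collapse of the adduct toward the tertiary ester followed by acyl migration. The fallback removes the carbonate by solvolysis and acetylates separately. It sets out from 15: LiOH (2 equiv, THF/H2O, 0 °C, stopped as soon as the carbonate is consumed) should give the diol [(1S,2S,3R,6S)-3-(benzoyloxy)-6-[(tert-butyldimethylsilyl)oxy]-1,2-dihydroxycyclohex-4-en-1-yl]methyl benzoate F4. Ac2O in pyridine (no DMAP, 0 °C) then acetylates the secondary O2–H and not the tertiary O1–H, which comes back to the route at 16.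

3. Step 4, the α-bromination. The risks are slow enolisation of the α-oxygenated acid chloride with incomplete bromination, or degradation under hot HBr. The fallback dehydrogenates at the imide stage by selenoxide elimination. It sets out from 7: (COCl)2 with DMF (cat.) in CH2Cl2 gives 8, which acylates 10 (toluene, 80 °C) to the saturated imide racemic 3-(2-oxo-1,3-dioxolane-4-carbonyl)oxazolidin-2-one F5. α-Selenenylation (LiN(SiMe3)2, then PhSeBr, THF, −78 °C) gives the selenide racemic 3-[2-oxo-4-(phenylselanyl)-1,3-dioxolane-4-carbonyl]oxazolidin-2-one F6. Oxidation with H2O2 (CH2Cl2, 0 °C) gives the selenoxide 3-[2-oxo-4-(benzeneseleninyl)-1,3-dioxolane-4-carbonyl]oxazolidin-2-one F7, whose syn-elimination toward the ring CH2 comes back to the route at 12.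

**Further compounds**
F1 | step 6 | (4S)-4-benzyl-3-(4-bromo-2-oxo-1,3-dioxolane-4-carbonyl)oxazolidin-2-one (both epimers at the C–Br carbon) | O=C1OCC(Br)(C(=O)N2[C@@H](Cc3ccccc3)COC2=O)O1
F2 | step 6 | (4S)-4-benzyl-3-(2-oxo-1,3-dioxole-4-carbonyl)oxazolidin-2-one | O=C1OC=C(O1)C(=O)N1[C@@H](Cc2ccccc2)COC1=O
F3 | step 6 | (3aS,4S,7R,7aS)-3a-[(4S)-4-benzyl-2-oxo-1,3-oxazolidine-3-carbonyl]-4-[(tert-butyldimethylsilyl)oxy]-2-oxo-3a,4,7,7a-tetrahydro-1,3-benzodioxol-7-yl benzoate | O=C1O[C@H]2[C@H](OC(=O)c3ccccc3)C=C[C@H](O[Si](C)(C)C(C)(C)C)[C@]2(O1)C(=O)N1[C@@H](Cc2ccccc2)COC1=O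
F4 | step 9 | [(1S,2S,3R,6S)-3-(benzoyloxy)-6-[(tert-butyldimethylsilyl)oxy]-1,2-dihydroxycyclohex-4-en-1-yl]methyl benzoate | O[C@H]1[C@H](OC(=O)c2ccccc2)C=C[C@H](O[Si](C)(C)C(C)(C)C)[C@]1(O)COC(=O)c1ccccc1
F5 | step 4 | racemic 3-(2-oxo-1,3-dioxolane-4-carbonyl)oxazolidin-2-one | O=C1OCC(C(=O)N2CCOC2=O)O1
F6 | step 4 | racemic 3-[2-oxo-4-(phenylselanyl)-1,3-dioxolane-4-carbonyl]oxazolidin-2-one | O=C1OCC([Se]c2ccccc2)(C(=O)N2CCOC2=O)O1
F7 | step 4 | 3-[2-oxo-4-(benzeneseleninyl)-1,3-dioxolane-4-carbonyl]oxazolidin-2-one (mixture of stereoisomers) | O=C1OCC([Se](=O)c2ccccc2)(C(=O)N2CCOC2=O)O1
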